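**Retrosynthetic overview**

1. The target comes from a fully protected macrolide by one cleavage of the MOM ether and the acetonide.
2. The 12-membered ring is closed at the cis C=C bond by Z-selective ring-closing metathesis; the ester C–O bond comes from Yamaguchi coupling of an aryl acid with a secondary alcohol.
3. The acid is a diaryl ether made by SNAr of an ortho-fluoro benzaldehyde with 5-hydroxy-2-methylbenzoic acid, then methylenation; the aldehyde comes from ortho-lithiation of a fluorinated saligenin acetonide.
4. Key C–C bond (carbinol–carbinol bond of the diol): an α-oxygenated allyl carbanion (d1 reagent, chiral Z-γ-alkoxyallylborane) adds to hexanal. Two natively electrophilic, oxygen-bearing carbons are joined and both stereocentres are set at once, instead of an acyl-anion (dithiane) addition followed by ketone reduction.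
5. Ring order: the 1,3-benzodioxine protecting ring first (step 2), the macrolactone ring second (step 7), the benzodioxine opened last (step 8); both arene rings are bought.

Assumption: the SMILES is taken at face value (S at both carbinol carbons, Z olefin), and allyl methoxymethyl ether, hexanal, 5-fluoro-2-hydroxybenzyl alcohol, 5-hydroxy-2-methylbenzoic acid and (+)-Ipc2BOMe are bought.

**Route**

Step 1
Reactants: 1 allyl methoxymethyl ether (3-(methoxymethoxy)prop-1-ene); 2 hexanal
Product: 5 syn-diol monoether (3S,4S)-3-(methoxymethoxy)non-1-en-4-ol, via 1-(methoxymethoxy)allyllithium 3 (not isolated), via Z-alkoxyallyl-diisopinocampheylborane 4 (not isolated)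
Conditions: s-BuLi, THF, −78 °C; (+)-Ipc2BOMe, −78 °C; BF3·OEt2, −78 °C; then 2, −78 °C, 3 h; NaOH, H2O2, 0 °C to rt
Reagents that add atoms: none
Why: Brown asymmetric γ-alkoxyallylboration, in which the O-chelated lithiated allyl ether is an α-oxygenated carbanion (d1 reagent) whose Z-allylborane adds to the Re face of hexanal through a closed chair transition state, so the Z geometry gives the syn (3S,4S) monoether (both stereocentres, typically >95:5 dr and about 90–95% ee) with the C4 hydroxyl free and the C3 oxygen already protected.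

Step 2
Reactants: 6 5-fluoro-2-hydroxybenzyl alcohol (4-fluoro-2-(hydroxymethyl)phenol)
Product: 7 acetonide 6-fluoro-2,2-dimethyl-4H-1,3-benzodioxine
Conditions: Me2C(OMe)2, TsOH·H2O (cat.), acetone, rt
Reagents that add atoms: 2,2-dimethoxypropane, COC(C)(C)OC
Why: Acid-catalysed transketalisation (acetonide formation) ties the phenol and the benzylic alcohol into one base-stable six-membered ketal.

Step 3
Reactants: 7 acetonide 6-fluoro-2,2-dimethyl-4H-1,3-benzodioxine
Product: 9 aldehyde 6-fluoro-2,2-dimethyl-4H-1,3-benzodioxine-5-carbaldehyde, via C5-aryllithium 8 (not isolated)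
Conditions: s-BuLi, THF, −78 °C, 1 h; DMF, −78 to 0 °C; NH4Cl (aq.)
Reagents that add atoms: N,N-dimethylformamide, CN(C)C=O
Why: Directed ortho-lithiation and formylation, where fluorine acidifies its ortho positions and the benzylic ketal oxygen coordinates lithium, so deprotonation is expected at C5 between the two groups, and −78 °C keeps the ortho-fluoro aryllithium from losing LiF to an aryne.

Step 4
Reactants: 9 aldehyde 6-fluoro-2,2-dimethyl-4H-1,3-benzodioxine-5-carbaldehyde; 10 5-hydroxy-2-methylbenzoic acid
Product: 11 diaryl ether 5-[(5-formyl-2,2-dimethyl-4H-1,3-benzodioxin-6-yl)oxy]-2-methylbenzoic acid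
Conditions: K2CO3 (2.5 equiv), DMSO, 110 °C; then 0.5 M HCl to pH 4, 0 °C
Reagents that add atoms: none
Why: Nucleophilic aromatic substitution (SNAr, addition–elimination), in which the ortho formyl group stabilises the Meisenheimer adduct so the phenoxide of the dianion displaces fluoride while the carboxylate is too weak a nucleophile to compete.

Step 5
Reactants: 11 diaryl ether 5-[(5-formyl-2,2-dimethyl-4H-1,3-benzodioxin-6-yl)oxy]-2-methylbenzoic acid
Product: 12 styrene acid 5-[(5-ethenyl-2,2-dimethyl-4H-1,3-benzodioxin-6-yl)oxy]-2-methylbenzoic acid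
Conditions: Ph3PCH3Br (3 equiv), KOtBu (4 equiv), THF, 0 °C to rt; then 0.5 M HCl to pH 4, 0 °C
Reagents that add atoms: methyltriphenylphosphonium bromide, C[P+](c1ccccc1)(c1ccccc1)c1ccccc1.[Br-]
Why: Wittig methylenation, in which the small unstabilised ylide adds even to the di-ortho-substituted aldehyde while the substrate is carried as its potassium carboxylate.

Step 6
Reactants: 12 styrene acid 5-[(5-ethenyl-2,2-dimethyl-4H-1,3-benzodioxin-6-yl)oxy]-2-methylbenzoic acid; 5 syn-diol monoether (3S,4S)-3-(methoxymethoxy)non-1-en-4-ol
Product: 14 diene ester (3S,4S)-3-(methoxymethoxy)non-1-en-4-yl 5-[(5-ethenyl-2,2-dimethyl-4H-1,3-benzodioxin-6-yl)oxy]-2-methylbenzoate, via mixed trichlorobenzoic anhydride 13 (not isolated)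
Conditions: 2,4,6-Cl3C6H2COCl, Et3N, THF, rt; then 5, DMAP, toluene, rt to 40 °C
Reagents that add atoms: none
Why: Yamaguchi esterification, in which DMAP attacks the less hindered acyl group of the mixed anhydride and the only free hydroxyl of 5 (C4) is acylated at oxygen, so both stereocentres are retained.

Step 7
Reactants: 14 diene ester (3S,4S)-3-(methoxymethoxy)non-1-en-4-yl 5-[(5-ethenyl-2,2-dimethyl-4H-1,3-benzodioxin-6-yl)oxy]-2-methylbenzoate
Product: 15 protected macrolide, the Z-configured 12-membered lactone of the target with the phenol and benzylic alcohol of ring B tied as the acetonide and the allylic oxygen as its MOM ether, S at both carbinol carbons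
Conditions: Mo(=N-1-adamantyl)(=CHCMe2Ph)(NC4H4)[O-2,6-(2,4,6-iPr3C6H2)2C6H3] (10 mol %), toluene (2 mM), 22–40 °C, 7 torr
Reagents that add atoms: none
Why: Z-selective ring-closing metathesis, in which the very large aryloxide of the hexavalent molybdenum monoaryloxide pyrrolide alkylidene forces both metallacyclobutane substituents toward the small imido ligand, so the ring closes to the cis styrenyl olefin under kinetic control while reduced pressure removes ethene and suppresses Z-to-E equilibration.

Step 8
Reactants: 15 protected macrolide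
Product: 16 target macrolide CNP0191798.1, 12-membered lactone of 5-aryloxy-2-methylbenzoic acid with (S)-pentyl carbinol ester carbon, adjacent (S)-allylic alcohol, Z styrenyl olefin and a ring B carrying CH2OH and OH
Conditions: Me2BBr (6 equiv), CH2Cl2, −78 °C; then NaHCO3 (aq.), THF, 0 °C
Reagents that add atoms: none
Why: Lewis-acid acetal cleavage (Guindon conditions), in which dimethylboron bromide opens both the MOM ether and the isopropylidene ketal at −78 °C by bromide capture of the oxocarbenium ions and bicarbonate hydrolysis then frees the three hydroxyls without strong protic acid (ionisation of the allylic or ortho-hydroxybenzylic alcohol) or base (acyl migration).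

**Compound list**

1 | allyl methoxymethyl ether, 3-(methoxymethoxy)prop-1-ene | C=CCOCOC | starting material
2 | hexanal | CCCCCC=O | starting material
3 | 1-(methoxymethoxy)allyllithium (O-chelated, Z-configured lithiated allyl ether) | [Li]C(C=C)OCOC | intermediate
4 | (Z)-[3-(methoxymethoxy)allyl]diisopinocampheylborane from (+)-Ipc2BOMe | COCO/C=C\CB([C@H]1C[C@H]2C[C@@H]([C@@H]1C)C2(C)C)[C@H]1C[C@H]2C[C@@H]([C@@H]1C)C2(C)C | intermediate
5 | (3S,4S)-3-(methoxymethoxy)non-1-en-4-ol | CCCCC[C@H](O)[C@@H](OCOC)C=C | intermediate
6 | 5-fluoro-2-hydroxybenzyl alcohol, 4-fluoro-2-(hydroxymethyl)phenol | OCc1cc(F)ccc1O | starting material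
7 | 6-fluoro-2,2-dimethyl-4H-1,3-benzodioxine | CC1(C)OCc2cc(F)ccc2O1 | intermediate
8 | (6-fluoro-2,2-dimethyl-4H-1,3-benzodioxin-5-yl)lithium | CC1(C)OCc2c([Li])c(F)ccc2O1 | intermediate
9 | 6-fluoro-2,2-dimethyl-4H-1,3-benzodioxine-5-carbaldehyde | CC1(C)OCc2c(C=O)c(F)ccc2O1 | intermediate
10 | 5-hydroxy-2-methylbenzoic acid | Cc1ccc(O)cc1C(=O)O | starting material
11 | 5-[(5-formyl-2,2-dimethyl-4H-1,3-benzodioxin-6-yl)oxy]-2-methylbenzoic acid | Cc1ccc(Oc2ccc3OC(C)(C)OCc3c2C=O)cc1C(=O)O | intermediate
12 | 5-[(5-ethenyl-2,2-dimethyl-4H-1,3-benzodioxin-6-yl)oxy]-2-methylbenzoic acid | Cc1ccc(Oc2ccc3OC(C)(C)OCc3c2C=C)cc1C(=O)O | intermediate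
13 | mixed anhydride of 12 with 2,4,6-trichlorobenzoic acid | Cc1ccc(Oc2ccc3OC(C)(C)OCc3c2C=C)cc1C(=O)OC(=O)c1c(Cl)cc(Cl)cc1Cl | intermediate
14 | (3S,4S)-3-(methoxymethoxy)non-1-en-4-yl 5-[(5-ethenyl-2,2-dimethyl-4H-1,3-benzodioxin-6-yl)oxy]-2-methylbenzoate | Cc1ccc(Oc2ccc3OC(C)(C)OCc3c2C=C)cc1C(=O)O[C@@H](CCCCC)[C@@H](OCOC)C=C | intermediate
15 | protected macrolide (Z olefin, acetonide on ring B, MOM on the allylic oxygen, S,S) | CCCCC[C@@H]1OC(=O)c2cc(ccc2C)Oc2ccc3OC(C)(C)OCc3c2/C=C\[C@@H]1OCOC | intermediate
16 | target macrolide CNP0191798.1 | CCCCC[C@@H]1OC(=O)c2cc(ccc2C)Oc2ccc(O)c(CO)c2/C=C\[C@@H]1O | target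

**Step count and risks**

Total step count: 8 (step 1 makes the diol fragment, steps 2–5 the diaryl ether acid, steps 6–8 join, cyclise and deprotect).
Longest linear sequence: 7 steps (6 → 7 → 9 → 11 → 12 → 14 → 15 → 16).

The three steps most likely to fail:

First risk, step 7. Both olefins are hindered (a di-ortho-substituted styrene and an allylic-ether olefin), and the cis isomer of this rigid 12-membered ring may not be the favoured one. The molybdenum catalyst may turn over slowly, give oligomers, or give the E isomer. The fallback sets out from 14 and comes back at 15. The ring is closed with the more robust second-generation Hoveyda–Grubbs catalyst RuCl2(=CH-2-(OiPr)C6H4)(1,3-dimesitylimidazolidin-2-ylidene) in toluene at 80 °C and 1 mM, accepting the E olefin, the E-configured protected macrolide F1. The geometry is then corrected in a separate photochemical step: triplet energy transfer from fac-Ir(ppy)3 under blue LEDs in MeCN at rt pumps the more conjugated E styrene into the twisted, poorly sensitised Z isomer 15. This fallback is itself uncertain, because both isomers of this di-ortho-substituted styrene are twisted.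

Second risk, step 3. Lithiation of 7 could take place at C7, the other, less hindered position ortho to fluorine, instead of C5. The fallback sets out from 7 and comes back at 9, using the wrong site as a blocking position. s-BuLi (THF, −78 °C) followed by Me3SiCl gives the C7-silylated arene (6-fluoro-2,2-dimethyl-4H-1,3-benzodioxin-7-yl)trimethylsilane F2. A second s-BuLi lithiation can then only take place at C5, the one remaining position ortho to fluorine, and DMF gives the silylated aldehyde 6-fluoro-2,2-dimethyl-7-(trimethylsilyl)-4H-1,3-benzodioxine-5-carbaldehyde F3. Fluoride-induced ipso-protodesilylation (CsF, wet DMF, 60 °C), helped by the ortho fluorine, returns 9.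

Third risk, step 8. The Lewis acid may ionise the cis-styrenyl allylic alcohol or the ortho-hydroxybenzylic alcohol, which can cyclise onto each other, or it may promote acyl migration. The fallback sets out from 14 and comes back at 16; it moves the acetal cleavage to a stage where the sensitive cis allylic alcohol does not yet exist and ends with a fluoride deprotection. Me2BBr (CH2Cl2, −78 °C, then NaHCO3) on 14 gives the triol diene ester F4. Et3SiOTf and 2,6-lutidine (CH2Cl2, −78 °C) give the tris(triethylsilyl) ether F5. The Z-selective ring-closing metathesis of step 7 gives the tris(triethylsilyl) macrolide F6. HF·pyridine in pyridine/THF at 0 °C then liberates 16 under nearly neutral conditions.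

**Further compounds**

F1 | step 7 | E-configured protected macrolide (E isomer of 15) | CCCCC[C@@H]1OC(=O)c2cc(ccc2C)Oc2ccc3OC(C)(C)OCc3c2/C=C/[C@@H]1OCOC
F2 | step 3 | (6-fluoro-2,2-dimethyl-4H-1,3-benzodioxin-7-yl)trimethylsilane | CC1(C)OCc2cc(F)c([Si](C)(C)C)cc2O1
F3 | step 3 | 6-fluoro-2,2-dimethyl-7-(trimethylsilyl)-4H-1,3-benzodioxine-5-carbaldehyde | CC1(C)OCc2c(C=O)c(F)c([Si](C)(C)C)cc2O1
F4 | step 8 | triol diene ester, (3S,4S)-3-hydroxynon-1-en-4-yl 5-[2-ethenyl-4-hydroxy-3-(hydroxymethyl)phenoxy]-2-methylbenzoate | Cc1ccc(Oc2ccc(O)c(CO)c2C=C)cc1C(=O)O[C@@H](CCCCC)[C@@H](O)C=C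
F5 | step 8 | tris(triethylsilyl) ether of F4 | Cc1ccc(Oc2ccc(O[Si](CC)(CC)CC)c(CO[Si](CC)(CC)CC)c2C=C)cc1C(=O)O[C@@H](CCCCC)[C@@H](O[Si](CC)(CC)CC)C=C
F6 | step 8 | tris(triethylsilyl) ether of the target macrolide (Z olefin) | CCCCC[C@@H]1OC(=O)c2cc(ccc2C)Oc2ccc(O[Si](CC)(CC)CC)c(CO[Si](CC)(CC)CC)c2/C=C\[C@@H]1O[Si](CC)(CC)CC
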